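**Retrosynthetic overview**
1. The target is a bromo-oxane (ring A) joined by a CH2CH2 link to a 1,3,4-trimethyl-7-oxabicyclo[2.2.1]heptane, i.e. a cyclohexane (ring B) spanned 1,4 by oxygen. Enabling feature: both bridge carbons of the oxabicycle (C1 and C4) are fully substituted and face each other across ring B, so the C4–O bond can be made last by a tertiary C1 alcohol capturing a tertiary C4 cation. Because C4 ends as a bridgehead, the bridge fixes its configuration, and a carboxyl group at C4 can serve as a traceless, configuration-free cation precursor.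
2. Last disconnection (key step): the oxolane ring O–C1–C6–C5–C4 of the oxabicycle, by anodic decarboxylation (Hofer–Moest) of a 4-hydroxycyclohexane-1-carboxylic acid; both epimers at the acid carbon converge.
3. Before it: face-selective methyl addition to a keto ester. The keto ester comes from C–C union of two fragments: alkylation of an enantioenriched cyclohexanone enolate (asymmetric conjugate methylation of a racemic Diels–Alder enone) with a bromo-oxane iodide, which sets the two ring CH centres trans.
4. Bromo-oxane: 6-endo bromoetherification of an (S)-linalool-derived dienediol. (S)-Linalool comes from geraniol by asymmetric epoxidation and reductive opening; the side chain is extended by one carbon via allylic oxidation, bromination and copper-catalysed Grignard coupling/Tamao oxidation.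
5. Order of ring formation: oxane ring A (step 7), cyclohexane ring B (step 9, separate fragment), oxygen bridge closing the oxolane ring (step 14).

Key step: step 14

Remark on the chemistry: the ester-bearing quaternary carbon of the cyclohexane fragment is carried through as both configurations, because step 14 turns it into a planar cation.

**Route**

Step 1
Reactants: 1 geraniol
Product: 2 [(2S,3S)-3-methyl-3-(4-methylpent-3-en-1-yl)oxiran-2-yl]methanol
Conditions: Ti(OiPr)4 (5 mol %), L-(+)-diethyl tartrate (7 mol %), t-BuOOH, 4 Å MS, CH2Cl2, −20 °C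
Reagents that add atoms: tert-butyl hydroperoxide, CC(C)(C)OO
Why: Sharpless asymmetric epoxidation: the titanium tartrate complex binds the allylic alcohol and delivers oxygen to one face of the 2,3-alkene only (L-(+)-tartrate gives 2S,3S), leaving the 6,7-alkene untouched.

Step 2
Reactants: 2 [(2S,3S)-3-methyl-3-(4-methylpent-3-en-1-yl)oxiran-2-yl]methanol
Product: 3 (2R,3S)-2-(iodomethyl)-3-methyl-3-(4-methylpent-3-en-1-yl)oxirane
Conditions: I2, PPh3, imidazole, CH2Cl2, 0 °C
Reagents that add atoms: iodine, II
Why: Appel-type iodination of the primary alcohol by SN2 at CH2; no stereocentre is touched (the change of descriptor at C2 is a priority change only).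

Step 3
Reactants: 3 (2R,3S)-2-(iodomethyl)-3-methyl-3-(4-methylpent-3-en-1-yl)oxirane
Product: 4 (S)-linalool, (3S)-3,7-dimethylocta-1,6-dien-3-ol
Conditions: Zn dust, AcOH, EtOH, 40 °C
Reagents that add atoms: none
Why: Reductive β-elimination of an epoxy iodide: zinc inserts into the C–I bond and the organozinc opens the oxirane to the tertiary allylic alcohol, the C3–O bond staying intact so that its configuration is carried over.

Step 4
Reactants: 4 (S)-linalool
Product: 5 (2E,6S)-2,6-dimethylocta-2,7-diene-1,6-diol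
Conditions: SeO2 (0.3 equiv), t-BuOOH (3 equiv), salicylic acid (10 mol %), CH2Cl2, rt
Reagents that add atoms: selenium dioxide (oxygen carrier), O=[Se]=O; tert-butyl hydroperoxide (terminal oxidant), CC(C)(C)OO
Why: Catalytic SeO2 allylic oxidation (ene reaction, then [2,3]-sigmatropic shift) hydroxylates the (E)-methyl group of the trisubstituted alkene selectively, and the monosubstituted vinyl group does not react.

Step 5
Reactants: 5 (2E,6S)-2,6-dimethylocta-2,7-diene-1,6-diol
Product: 6 (3S,6E)-8-bromo-3,7-dimethylocta-1,6-dien-3-ol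
Conditions: CBr4, PPh3, CH2Cl2, −30 to 0 °C
Reagents that add atoms: carbon tetrabromide, BrC(Br)(Br)Br
Why: Appel bromination: the primary allylic hydroxyl reacts much faster than the hindered tertiary one, and SN2 at CH2 keeps the E alkene.

Step 6
Reactants: 6 (3S,6E)-8-bromo-3,7-dimethylocta-1,6-dien-3-ol
Product: 8 (3S,6E)-3,7-dimethylnona-1,6-diene-3,9-diol, via silane 7 (not isolated)
Conditions: (i-PrO)Me2SiCH2MgCl (2.5 equiv), Li2CuCl4 (3 mol %), THF, −40 to 0 °C; then KF, KHCO3, 30% H2O2, MeOH/THF, rt
Reagents that add atoms: [(isopropoxy)dimethylsilyl]methylmagnesium chloride, CC(C)O[Si](C)(C)C[Mg]Cl; hydrogen peroxide, OO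
Why: Copper-catalysed coupling of a Grignard reagent with a primary allylic bromide at the α-carbon with retention of the E geometry, followed by Tamao oxidation of the C–Si bond, together a hydroxymethyl-anion homologation.

Step 7
Reactants: 8 (3S,6E)-3,7-dimethylnona-1,6-diene-3,9-diol
Product: 9 2-[(2S,3R,6S)-3-bromo-6-ethenyl-2,6-dimethyloxan-2-yl]ethan-1-ol
Conditions: 2,4,4,6-tetrabromocyclohexa-2,5-dienone (1.1 equiv), MeNO2, 0 °C to rt, dark
Reagents that add atoms: 2,4,4,6-tetrabromocyclohexa-2,5-dienone, O=C1C(Br)=CC(Br)(Br)C=C1Br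
Why: Bromonium-induced 6-endo cycloetherification: the tertiary hydroxyl opens the bromonium ion at its tertiary carbon in a chair, and anti addition across the E alkene puts Br trans to the hydroxyethyl chain, while C6 comes unchanged from 4; no bias is expected between the two chairs that differ at C6, so the (2R,3S,6S) isomer and the 5-exo oxolanes have to be removed by chromatography.

Step 8
Reactants: 9 2-[(2S,3R,6S)-3-bromo-6-ethenyl-2,6-dimethyloxan-2-yl]ethan-1-ol
Product: 10 (2S,3R,6S)-3-bromo-6-ethenyl-2-(2-iodoethyl)-2,6-dimethyloxane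
Conditions: I2, PPh3, imidazole, CH2Cl2, 0 °C to rt
Reagents that add atoms: iodine, II
Why: Appel-type iodination of the primary alcohol; the hindered secondary bromide and the vinyl group are inert to the phosphonium iodide.

Step 9
Reactants: 11 (E)-1-methoxy-3-(trimethylsilyloxy)buta-1,3-diene; 12 tert-butyl methacrylate
Product: 14 tert-butyl 1-methyl-4-oxocyclohex-2-ene-1-carboxylate (racemic), via cycloadduct 13 (not isolated)
Conditions: toluene, 130 °C (sealed tube); then 0.1 M HCl, THF, 0 °C
Reagents that add atoms: none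
Why: Diels–Alder reaction whose regiochemistry is set by the 1-methoxy and 3-siloxy groups of the diene (ester-bearing carbon next to the methoxy carbon), then acid hydrolysis of the silyl enol ether and β-elimination of methanol to the enone; the quaternary centre need not be controlled.

Step 10
Reactants: 14 tert-butyl 1-methyl-4-oxocyclohex-2-ene-1-carboxylate
Product: 16 tert-butyl (2R)-1,2-dimethyl-4-(trimethylsilyloxy)cyclohex-3-ene-1-carboxylate (both C1 epimers), via methylzinc enolate 15 (not isolated)
Conditions: Me2Zn (2 equiv), Cu(OTf)2 (3 mol %), (S,R,R)-phosphoramidite from (S)-BINOL and bis[(R)-1-phenylethyl]amine (6 mol %), toluene, −10 °C; then TMSOTf (2 equiv), −10 to 0 °C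
Reagents that add atoms: dimethylzinc, C[Zn]C; trimethylsilyl trifluoromethanesulfonate, C[Si](C)(C)OS(=O)(=O)C(F)(F)F
Why: Copper-catalysed asymmetric conjugate addition of a dialkylzinc with silyl trapping of the zinc enolate: the ligand, not the nearly equal Me/ester pair at C1, should select the face of the β-carbon (the sense that gives (S)-3-alkylcyclohexanones from cyclohex-2-enone, here 2R), so both enantiomers of 14 should give the same configuration at the new methyl-bearing carbon and differ only at C1.

Step 11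
Reactants: 16 tert-butyl (2R)-1,2-dimethyl-4-(trimethylsilyloxy)cyclohex-3-ene-1-carboxylate; 10 (2S,3R,6S)-3-bromo-6-ethenyl-2-(2-iodoethyl)-2,6-dimethyloxane
Product: 18 tert-butyl (2R,3R)-3-{2-[(2S,3R,6S)-3-bromo-6-ethenyl-2,6-dimethyloxan-2-yl]ethyl}-1,2-dimethyl-4-oxocyclohexane-1-carboxylate (both C1 epimers), via lithium enolate 17 (not isolated)
Conditions: 16 (2.5 equiv), MeLi (2.4 equiv), THF, 0 °C; DMPU; then 10 (1 equiv), −40 to 0 °C
Reagents that add atoms: none
Why: Regiospecific lithium enolate generation from the silyl enol ether, then SN2 alkylation by the primary iodide: the electrophile enters axially, anti to the adjacent C2 methyl group, setting C3 as R (2,3-trans) under kinetic control, while the equatorial secondary bromide (no antiperiplanar hydrogen) and the hindered tert-butyl ester are expected to survive.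

Step 12
Reactants: 18 tert-butyl (2R,3R)-3-{2-[(2S,3R,6S)-3-bromo-6-ethenyl-2,6-dimethyloxan-2-yl]ethyl}-1,2-dimethyl-4-oxocyclohexane-1-carboxylate
Product: 19 tert-butyl (2R,3R,4R)-3-{2-[(2S,3R,6S)-3-bromo-6-ethenyl-2,6-dimethyloxan-2-yl]ethyl}-4-hydroxy-1,2,4-trimethylcyclohexane-1-carboxylate (both C1 epimers)
Conditions: MeAl(OAr)2 (Ar = 2,6-di-tert-butyl-4-methylphenyl, 3 equiv), toluene, −78 °C; MeLi (3 equiv), −78 °C
Reagents that add atoms: methyllithium, [Li]C
Why: Amphiphilic carbonyl methylation: the bulky aluminium phenoxide binds the ketone from its open equatorial side so that MeLi attacks axially, giving the equatorial alcohol trans to the adjacent side chain (4R), the epimer that MeLi or MeMgBr alone would not favour.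

Step 13
Reactants: 19 tert-butyl (2R,3R,4R)-3-{2-[(2S,3R,6S)-3-bromo-6-ethenyl-2,6-dimethyloxan-2-yl]ethyl}-4-hydroxy-1,2,4-trimethylcyclohexane-1-carboxylate
Product: 21 (2R,3R,4R)-3-{2-[(2S,3R,6S)-3-bromo-6-ethenyl-2,6-dimethyloxan-2-yl]ethyl}-4-hydroxy-1,2,4-trimethylcyclohexane-1-carboxylic acid (both C1 epimers), via bis(trimethylsilyl) derivative 20 (not isolated)
Conditions: TMSOTf (4 equiv), 2,6-lutidine (6 equiv), CH2Cl2, 0 °C; then MeOH, aq. citric acid, 0 °C
Reagents that add atoms: none
Why: Silyl triflate-mediated cleavage of a tert-butyl ester (loss of 2-methylpropene) under lutidine buffering, the tertiary alcohol being masked in the flask as its TMS ether, then mild methanolysis of both silyl groups; no stereocentre is touched.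

Step 14
Reactants: 21 (2R,3R,4R)-3-{2-[(2S,3R,6S)-3-bromo-6-ethenyl-2,6-dimethyloxan-2-yl]ethyl}-4-hydroxy-1,2,4-trimethylcyclohexane-1-carboxylic acid
Product: 22 dactylopyranoid, (2S,3R,6S)-3-bromo-6-ethenyl-2,6-dimethyl-2-{2-[(1R,2R,3R,4S)-1,3,4-trimethyl-7-oxabicyclo[2.2.1]heptan-2-yl]ethyl}oxane
Conditions: graphite anode, Pt cathode, undivided cell, constant current 5 mA (ca. 3 F/mol), 2,4,6-collidine (3 equiv), n-Bu4NPF6 (0.1 M), 3 Å MS, CH2Cl2, rt; no silver salt
Reagents that add atoms: none
Why: Proposed new method: two-electron anodic oxidation of the collidinium carboxylate at graphite (Hofer–Moest pathway) expels CO2 and leaves the tertiary carbocation at the former acid carbon, which the tertiary hydroxyl captures across the ring; the closest known reaction type is the anodic decarboxylative etherification of tertiary acids with alcohols, together with the acid-mediated closure of terpinen-4-ol to 1,4-cineole, neither shown for a transannular bis-tertiary bridged ether. The oxolane ring (O, C1, C6, C5, C4 of the oxabicycle) closes by intramolecular SN1 capture through the boat of the cyclohexane, reached by a half-flip of the ground-state chair that turns the equatorial C–O bond into a flagpole bond; no bond is broken at the cationic carbon and the same bond completes the bicycle. The only new stereocentre, bridgehead C4 (S), is set by the tether: oxygen can reach only the face on which it already stands at the carbinol carbon (fixed in step 12), so both acid epimers of 21 converge on one product. The step needs capture to outrun E1 proton loss and 1,2-hydride shift from the neighbouring CH; the 1,4 disposition of the two centres, the non-nucleophilic medium and a low current density should secure this. It also needs chemoselectivity: only the carboxylate is oxidised at this potential (vinyl group, ethers and the C–Br bond are inert), and silver salts are left out because Ag+ would ionise the secondary bromide, protons being reduced at the Pt cathode instead.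

**Compound list**
1 | geraniol, (2E)-3,7-dimethylocta-2,6-dien-1-ol | CC(C)=CCC/C(C)=C/CO | starting material
2 | [(2S,3S)-3-methyl-3-(4-methylpent-3-en-1-yl)oxiran-2-yl]methanol | CC(C)=CCC[C@]1(C)O[C@H]1CO | intermediate
3 | (2R,3S)-2-(iodomethyl)-3-methyl-3-(4-methylpent-3-en-1-yl)oxirane | CC(C)=CCC[C@]1(C)O[C@H]1CI | intermediate
4 | (S)-linalool, (3S)-3,7-dimethylocta-1,6-dien-3-ol | C=C[C@@](C)(O)CCC=C(C)C | intermediate
5 | (2E,6S)-2,6-dimethylocta-2,7-diene-1,6-diol | C=C[C@@](C)(O)CC/C=C(\C)CO | intermediate
6 | (3S,6E)-8-bromo-3,7-dimethylocta-1,6-dien-3-ol | C=C[C@@](C)(O)CC/C=C(\C)CBr | intermediate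
7 | (3S,6E)-9-[dimethyl(propan-2-yloxy)silyl]-3,7-dimethylnona-1,6-dien-3-ol (magnesium alkoxide in the flask) | C=C[C@@](C)(O)CC/C=C(\C)CC[Si](C)(C)OC(C)C | intermediate
8 | (3S,6E)-3,7-dimethylnona-1,6-diene-3,9-diol | C=C[C@@](C)(O)CC/C=C(\C)CCO | intermediate
9 | 2-[(2S,3R,6S)-3-bromo-6-ethenyl-2,6-dimethyloxan-2-yl]ethan-1-ol | C=C[C@]1(C)CC[C@@H](Br)[C@](C)(CCO)O1 | intermediate
10 | (2S,3R,6S)-3-bromo-6-ethenyl-2-(2-iodoethyl)-2,6-dimethyloxane | C=C[C@]1(C)CC[C@@H](Br)[C@](C)(CCI)O1 | intermediate
11 | (E)-1-methoxy-3-(trimethylsilyloxy)buta-1,3-diene | CO/C=C/C(=C)O[Si](C)(C)C | starting material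
12 | tert-butyl methacrylate | CC(=C)C(=O)OC(C)(C)C | starting material
13 | tert-butyl 2-methoxy-1-methyl-4-(trimethylsilyloxy)cyclohex-3-ene-1-carboxylate (racemic, diastereomers) | COC1C=C(O[Si](C)(C)C)CCC1(C)C(=O)OC(C)(C)C | intermediate
14 | tert-butyl 1-methyl-4-oxocyclohex-2-ene-1-carboxylate (racemic) | CC1(C=CC(=O)CC1)C(=O)OC(C)(C)C | intermediate
15 | methylzinc enolate, tert-butyl (2R)-1,2-dimethyl-4-[(methylzincio)oxy]cyclohex-3-ene-1-carboxylate (C1 epimers) | C[C@@H]1C=C(O[Zn]C)CCC1(C)C(=O)OC(C)(C)C | intermediate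
16 | tert-butyl (2R)-1,2-dimethyl-4-(trimethylsilyloxy)cyclohex-3-ene-1-carboxylate (C1 epimers) | C[C@@H]1C=C(O[Si](C)(C)C)CCC1(C)C(=O)OC(C)(C)C | intermediate
17 | lithium enolate, tert-butyl (2R)-4-(lithiooxy)-1,2-dimethylcyclohex-3-ene-1-carboxylate (C1 epimers) | C[C@@H]1C=C(O[Li])CCC1(C)C(=O)OC(C)(C)C | intermediate
18 | tert-butyl (2R,3R)-3-{2-[(2S,3R,6S)-3-bromo-6-ethenyl-2,6-dimethyloxan-2-yl]ethyl}-1,2-dimethyl-4-oxocyclohexane-1-carboxylate (C1 epimers) | C=C[C@]1(C)CC[C@@H](Br)[C@](C)(CC[C@@H]2[C@@H](C)C(C)(C(=O)OC(C)(C)C)CCC2=O)O1 | intermediate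
19 | tert-butyl (2R,3R,4R)-3-{2-[(2S,3R,6S)-3-bromo-6-ethenyl-2,6-dimethyloxan-2-yl]ethyl}-4-hydroxy-1,2,4-trimethylcyclohexane-1-carboxylate (C1 epimers) | C=C[C@]1(C)CC[C@@H](Br)[C@](C)(CC[C@@H]2[C@@H](C)C(C)(C(=O)OC(C)(C)C)CC[C@@]2(C)O)O1 | intermediate
20 | trimethylsilyl (2R,3R,4R)-3-{2-[(2S,3R,6S)-3-bromo-6-ethenyl-2,6-dimethyloxan-2-yl]ethyl}-1,2,4-trimethyl-4-(trimethylsilyloxy)cyclohexane-1-carboxylate (C1 epimers) | C=C[C@]1(C)CC[C@@H](Br)[C@](C)(CC[C@@H]2[C@@H](C)C(C)(C(=O)O[Si](C)(C)C)CC[C@@]2(C)O[Si](C)(C)C)O1 | intermediate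
21 | (2R,3R,4R)-3-{2-[(2S,3R,6S)-3-bromo-6-ethenyl-2,6-dimethyloxan-2-yl]ethyl}-4-hydroxy-1,2,4-trimethylcyclohexane-1-carboxylic acid (C1 epimers) | C=C[C@]1(C)CC[C@@H](Br)[C@](C)(CC[C@@H]2[C@@H](C)C(C)(C(=O)O)CC[C@@]2(C)O)O1 | intermediate
22 | dactylopyranoid, (2S,3R,6S)-3-bromo-6-ethenyl-2,6-dimethyl-2-{2-[(1R,2R,3R,4S)-1,3,4-trimethyl-7-oxabicyclo[2.2.1]heptan-2-yl]ethyl}oxane | C=C[C@]1(C)CC[C@@H](Br)[C@](C)(CC[C@@H]2[C@@H](C)[C@]3(C)CC[C@@]2(C)O3)O1 | target

**Step count and risks**
Total steps: 14. Longest linear sequence: 12 (steps 1–8, then 11–14); the cyclohexane fragment takes 2 steps (9–10).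

Steps most likely to fail:

Step 14 (proposed new method). Capture of the cation by the hydroxyl may be outrun by proton loss, by hydride shift from the neighbouring CH, or by fragmentation that follows such a shift. Fallback with known chemistry, which separates decarboxylation from C–O bond formation: from 21, photochemical decarboxylative desaturation (9-mesitylacridine, Co(dmgH)2(py)Cl, blue light, CH2Cl2) should give the exocyclic alkene (1R,2R,3R)-2-{2-[(2S,3R,6S)-3-bromo-6-ethenyl-2,6-dimethyloxan-2-yl]ethyl}-1,3-dimethyl-4-methylidenecyclohexan-1-ol F1, accompanied by its endocyclic 4,5-ene isomer, which is equally usable. Camphorsulfonic acid (catalytic) in CH2Cl2 at 0 °C then closes the bridge by Markovnikov transannular hydroalkoxylation, the reaction by which terpinen-4-ol gives 1,4-cineole, and the route is rejoined at 22.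

Step 7. Closure to the five-membered ethers (5-exo) may compete with the 6-endo mode, and no facial bias toward the wanted C6 relationship is expected. Fallback that replaces direct halocyclisation by reversible, strongly Markovnikov mercuration: from 8, Hg(O2CCF3)2 in MeNO2 at −20 °C should give the six-membered organomercurial 2-[(2S,3R,6S)-6-ethenyl-2,6-dimethyl-3-(trifluoroacetoxymercurio)oxan-2-yl]ethan-1-ol F2, converted by aqueous KBr into 2-[(2S,3R,6S)-3-(bromomercurio)-6-ethenyl-2,6-dimethyloxan-2-yl]ethan-1-ol F3. Brominative demercuration with retention (Br2, LiBr, pyridine, 0 °C) returns to the route at 9. This addresses the ring-size problem only; the (2R,3S,6S) isomer is still removed by chromatography.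

Step 10. On the racemic enone the ligand must override the substrate bias of one enantiomer, so the configuration of the methyl-bearing carbon may be eroded. Fallback that removes the mismatched pairing by desymmetrising an achiral dienone: from 14, dehydrogenation with DDQ (dioxane, reflux) should give tert-butyl 1-methyl-4-oxocyclohexa-2,5-diene-1-carboxylate F4. The same Me2Zn/Cu(OTf)2/phosphoramidite addition gives the methylzinc dienolate tert-butyl (6R)-1,6-dimethyl-4-[(methylzincio)oxy]cyclohexa-2,4-diene-1-carboxylate F5, silylated with TMSOTf to tert-butyl (6R)-1,6-dimethyl-4-(trimethylsilyloxy)cyclohexa-2,4-diene-1-carboxylate F6. MeLi then gives the lithium dienolate tert-butyl (6R)-4-(lithiooxy)-1,6-dimethylcyclohexa-2,4-diene-1-carboxylate F7, which is alkylated with 10 as in step 11 to tert-butyl (5R,6R)-5-{2-[(2S,3R,6S)-3-bromo-6-ethenyl-2,6-dimethyloxan-2-yl]ethyl}-1,6-dimethyl-4-oxocyclohex-2-ene-1-carboxylate F8. Conjugate reduction of the remaining enone with [(Ph3P)CuH]6 (toluene, rt), which spares the vinyl group, returns to the route at 18.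

**Further compounds**
F1 | step 14 | (1R,2R,3R)-2-{2-[(2S,3R,6S)-3-bromo-6-ethenyl-2,6-dimethyloxan-2-yl]ethyl}-1,3-dimethyl-4-methylidenecyclohexan-1-ol | C=C[C@]1(C)CC[C@@H](Br)[C@](C)(CC[C@@H]2[C@@H](C)C(=C)CC[C@@]2(C)O)O1
F2 | step 7 | 2-[(2S,3R,6S)-6-ethenyl-2,6-dimethyl-3-(trifluoroacetoxymercurio)oxan-2-yl]ethan-1-ol | C=C[C@]1(C)CC[C@@H]([Hg]OC(=O)C(F)(F)F)[C@](C)(CCO)O1
F3 | step 7 | 2-[(2S,3R,6S)-3-(bromomercurio)-6-ethenyl-2,6-dimethyloxan-2-yl]ethan-1-ol | C=C[C@]1(C)CC[C@@H]([Hg]Br)[C@](C)(CCO)O1
F4 | step 10 | tert-butyl 1-methyl-4-oxocyclohexa-2,5-diene-1-carboxylate | CC1(C=CC(=O)C=C1)C(=O)OC(C)(C)C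
F5 | step 10 | tert-butyl (6R)-1,6-dimethyl-4-[(methylzincio)oxy]cyclohexa-2,4-diene-1-carboxylate | C[C@@H]1C=C(O[Zn]C)C=CC1(C)C(=O)OC(C)(C)C
F6 | step 10 | tert-butyl (6R)-1,6-dimethyl-4-(trimethylsilyloxy)cyclohexa-2,4-diene-1-carboxylate | C[C@@H]1C=C(O[Si](C)(C)C)C=CC1(C)C(=O)OC(C)(C)C
F7 | step 10 | tert-butyl (6R)-4-(lithiooxy)-1,6-dimethylcyclohexa-2,4-diene-1-carboxylate | C[C@@H]1C=C(O[Li])C=CC1(C)C(=O)OC(C)(C)C
F8 | step 10 | tert-butyl (5R,6R)-5-{2-[(2S,3R,6S)-3-bromo-6-ethenyl-2,6-dimethyloxan-2-yl]ethyl}-1,6-dimethyl-4-oxocyclohex-2-ene-1-carboxylate | C=C[C@]1(C)CC[C@@H](Br)[C@](C)(CC[C@@H]2[C@@H](C)C(C)(C(=O)OC(C)(C)C)C=CC2=O)O1
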